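The cyclohexenone is cut at C7–C8 and C5–C6 (spiro[4.5]decane numbering, C5 spiro). This removes C6(CH3)=C7H as propyne and folds C8, C9, C10 and C5 back into a cyclobutanone, a 3-methyl-5-acyloxy-7-isopropenylspiro[3.4]octan-1-one. In one flask 1-propynyllithium adds to the strained ketone (C7–C8). A photocatalytically generated alkoxy radical then opens the four-membered ring at its quaternary corner, and the tertiary C5 radical closes 6-endo-dig on the ynone (C5–C6). The step exploits the fully substituted atom C5 shared by both rings. Flanked by the C4 acyloxy group, it is both the best radical-forming corner and the stereocontrol element. The ketone comes from (S)-limonene.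

Key step: step 11

Remark: C1–C10 follow the target numbering (C2 isopropenyl, C4 isobutyrate, C5 spiro, C6 vinylic methyl carbon, C8 ketone, C9 acetate, C10 methyl). The two tertiary carbinol centres made by organometallic addition are drawn as the expected major epimers, and both are erased in the following event.

Step 1
Reactants: 1 (S)-(−)-limonene
Product: 2 (3S)-6-oxo-3-(prop-1-en-2-yl)heptanal
Conditions: O3 (1 equiv), CH2Cl2/MeOH, −78 °C; then Me2S
Reagents that add atoms: ozone, [O-][O+]=O
Why: Ozonolysis with one equivalent of ozone should cleave the electron-richer trisubstituted ring alkene in preference to the 1,1-disubstituted isopropenyl group, and the stereocentre (C2 of the target) comes unchanged from the chiral pool.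

Step 2
Reactants: 2 (3S)-6-oxo-3-(prop-1-en-2-yl)heptanal
Product: 3 1-[(4R)-4-(prop-1-en-2-yl)cyclopent-1-en-1-yl]ethanone
Conditions: KOH (2% aq), Et2O, rt
Reagents that add atoms: none
Why: In this hydroxide-mediated intramolecular aldol condensation the internal ketone enolate attacks the more electrophilic aldehyde in a five-membered closure and dehydration gives the conjugated acetylcyclopentene without touching the stereocentre.

Step 3
Reactants: 3 1-[(4R)-4-(prop-1-en-2-yl)cyclopent-1-en-1-yl]ethanone
Product: 4 trimethyl({1-[(4R)-4-(prop-1-en-2-yl)cyclopent-1-en-1-yl]ethenyl}oxy)silane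
Conditions: Me3SiOTf, Et3N, CH2Cl2, 0 °C
Reagents that add atoms: trimethylsilyl trifluoromethanesulfonate, C[Si](C)(C)OS(=O)(=O)C(F)(F)F
Why: Soft enolisation of the methyl ketone with silyl triflate and amine should give the cross-conjugated 2-silyloxydiene because the CH3 group carries the only α-hydrogens.

Step 4
Reactants: 4 trimethyl({1-[(4R)-4-(prop-1-en-2-yl)cyclopent-1-en-1-yl]ethenyl}oxy)silane
Product: 5 trimethyl({1-[(4R)-4-(prop-1-en-2-yl)cyclopent-1-en-1-yl]cyclopropyl}oxy)silane
Conditions: Et2Zn, CH2I2 (1.1 equiv), CH2Cl2, −10 °C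
Reagents that add atoms: diiodomethane, ICI
Why: The Simmons–Smith cyclopropanation (Furukawa variant) uses an electrophilic carbenoid that should pick the silyl enol ether C=C over the two unactivated alkenes when about one equivalent is used.

Step 5
Reactants: 5 trimethyl({1-[(4R)-4-(prop-1-en-2-yl)cyclopent-1-en-1-yl]cyclopropyl}oxy)silane
Product: 7 5-hydroxy-7-(prop-1-en-2-yl)spiro[3.4]octan-1-one (OH trans to isopropenyl; carbonyl carbon C1 cis to OH), via silyloxycyclopropyl epoxide 6 (not isolated)
Conditions: mCPBA, CH2Cl2, −20 to 0 °C; aq. citric acid work-up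
Reagents that add atoms: 3-chloroperoxybenzoic acid, O=C(OO)c1cccc(Cl)c1
Why: Prilezhaev epoxidation of the trisubstituted ring alkene should be faster than at the isopropenyl group and occur anti to it, which sets C4–O, and the acid-triggered semipinacol ring expansion then moves a cyclopropane CH2 to the tertiary epoxide carbon anti to its C–O bond, which fixes the spiro centre.

Step 6
Reactants: 7 5-hydroxy-7-(prop-1-en-2-yl)spiro[3.4]octan-1-one
Product: 8 1-oxo-7-(prop-1-en-2-yl)spiro[3.4]octan-5-yl 2-methylpropanoate
Conditions: i-PrCOCl, pyridine, DMAP (cat.), CH2Cl2, 0 °C to rt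
Reagents that add atoms: isobutyryl chloride, CC(C)C(=O)Cl
Why: DMAP-catalysed O-acylation installs the final C4 ester with retention, under conditions too mild for retro-aldol opening of the β-hydroxy ketone.

Step 7
Reactants: 8 1-oxo-7-(prop-1-en-2-yl)spiro[3.4]octan-5-yl 2-methylpropanoate
Product: 10 1-oxo-7-(prop-1-en-2-yl)spiro[3.4]oct-2-en-5-yl 2-methylpropanoate, via silyl enol ether 9 (not isolated)
Conditions: LiN(SiMe3)2, Me3SiCl, THF, −78 °C; then Pd(OAc)2, MeCN, rt
Reagents that add atoms: none
Why: In this Saegusa–Ito oxidation the ketone can enolise only towards its CH2 group (the other α-carbon is quaternary and the ester is less acidic), and syn β-hydride elimination from the palladium enolate gives the 4,4-disubstituted cyclobutenone.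

Step 8
Reactants: 10 1-oxo-7-(prop-1-en-2-yl)spiro[3.4]oct-2-en-5-yl 2-methylpropanoate
Product: 11 1-hydroxy-1-methyl-7-(prop-1-en-2-yl)spiro[3.4]oct-2-en-5-yl 2-methylpropanoate
Conditions: MeLi, CeCl3, THF, −78 °C
Reagents that add atoms: methyllithium, [Li]C
Why: The weakly basic organocerium reagent should add 1,2 to the strained enone carbonyl, from the face away from the ester-bearing carbon, much faster than to the hindered ester.

Step 9
Reactants: 11 1-hydroxy-1-methyl-7-(prop-1-en-2-yl)spiro[3.4]oct-2-en-5-yl 2-methylpropanoate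
Product: 12 3-methyl-1-oxo-7-(prop-1-en-2-yl)spiro[3.4]oct-2-en-5-yl 2-methylpropanoate (carbonyl carbon now trans and methyl-bearing carbon cis to the ester)
Conditions: pyridinium chlorochromate, 4 Å MS, CH2Cl2, rt
Reagents that add atoms: pyridinium chlorochromate, [O-][Cr](=O)(=O)Cl.c1cc[nH+]cc1
Why: In the Babler–Dauben oxidative transposition the chromate ester of the tertiary allylic alcohol undergoes a suprafacial [3,3] shift and is oxidised, so the two cyclobutane arms at the unchanged spiro atom exchange roles and the future C10 ends on the same face as the C4 ester.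

Step 10
Reactants: 12 3-methyl-1-oxo-7-(prop-1-en-2-yl)spiro[3.4]oct-2-en-5-yl 2-methylpropanoate
Product: 13 3-methyl-1-oxo-7-(prop-1-en-2-yl)spiro[3.4]octan-5-yl 2-methylpropanoate (3-CH3 syn to C5 on the cyclobutane)
Conditions: [(Ph3P)CuH]6, toluene, rt; aq. work-up
Reagents that add atoms: none
Why: In this copper hydride 1,4-reduction the hydride should reach the β-carbon from the cyclobutenone face turned away from the nearby C4 isobutyrate, which sets C10 with its methyl group syn to C4, while ester and isolated alkene are inert.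

Step 11
Reactants: 13 3-methyl-1-oxo-7-(prop-1-en-2-yl)spiro[3.4]octan-5-yl 2-methylpropanoate; 14 1-propynyllithium
Product: 16 6,10-dimethyl-8-oxo-2-(prop-1-en-2-yl)spiro[4.5]dec-6-en-4-yl 2-methylpropanoate, via propargylic cyclobutanol 15 (not isolated)
Conditions: 14, THF, −78 °C; then (BuO)2P(O)OH (1 equiv); then [Ir(dF(CF3)ppy)2(5,5'-d(CF3)bpy)]PF6 (2 mol %), 2,4,6-triisopropylbenzenethiol (10 mol %), PhCF3, blue LED, rt
Reagents that add atoms: 1-propynyllithium (14), [Li]C#CC
Why: Proposed new method: the acetylide adds to the strained cyclobutanone carbonyl much faster than to the hindered isobutyrate and makes C7–C8 (carbinol 15), and the dibutyl phosphate quench leaves the hydrogen-bond-accepting base with which the excited iridium complex takes proton and electron from the O–H bond. The cyclobutyloxy radical releases ring strain by β-scission, and of its two ring bonds only the one to the quaternary spiro carbon should break because it gives a tertiary instead of a primary radical; this is the site selectivity the step needs, and the substitution of C5 secures it. The nucleophilic C5 radical then adds to the electrophilic β-carbon of the tethered ynone in a polarity-matched 6-endo-dig closure that forms C5–C6 and the cyclohexenone (5-exo-dig attack at the α-carbon is electronically mismatched), and the σ-vinyl radical at C7 takes hydrogen from the thiol, whose thiyl radical is reduced by the iridium complex to close the cycle. The planar C5 radical should be attacked anti to the adjacent C4 isobutyrate, the face the carbonyl carbon has just left, so C6 ends trans and C10 cis to the ester, while C2, C4 and C10 are not touched. The closest known reaction types are the proton-coupled-electron-transfer n+2 ring expansion of 1-alkenylcycloalkanols and the regioselective radical opening of tertiary cyclobutanols; the alkynyl carbinol as substrate and the telescoping with the acetylide addition are the new elements.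

Step 12
Reactants: 16 6,10-dimethyl-8-oxo-2-(prop-1-en-2-yl)spiro[4.5]dec-6-en-4-yl 2-methylpropanoate
Product: 18 (2S,4R,5R,9R,10S)-9-acetoxy-6,10-dimethyl-8-oxo-2-(prop-1-en-2-yl)spiro[4.5]dec-6-en-4-yl 2-methylpropanoate (target), via potassium alkoxide 17 (not isolated)
Conditions: KN(SiMe3)2, THF, −78 °C; 2-(phenylsulfonyl)-3-phenyloxaziridine; then Ac2O, −78 °C to rt
Reagents that add atoms: 2-(phenylsulfonyl)-3-phenyloxaziridine, O=S(=O)(c1ccccc1)N1OC1c1ccccc1; acetic anhydride, CC(=O)OC(C)=O
Why: Kinetic α′-deprotonation of the enone (more acidic than the hindered ester) and Davis oxidation from the enolate face anti to the neighbouring C10 methyl group should set C9 with oxygen trans to CH3, and the alkoxide is acetylated in the same flask.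

Compound list
1 | (S)-(−)-limonene | CC1=CC[C@H](CC1)C(C)=C | starting material
2 | (3S)-6-oxo-3-(prop-1-en-2-yl)heptanal | O=CC[C@H](CCC(C)=O)C(C)=C | intermediate
3 | 1-[(4R)-4-(prop-1-en-2-yl)cyclopent-1-en-1-yl]ethanone | CC(=O)C1=CC[C@H](C1)C(C)=C | intermediate
4 | trimethyl({1-[(4R)-4-(prop-1-en-2-yl)cyclopent-1-en-1-yl]ethenyl}oxy)silane | C=C(O[Si](C)(C)C)C1=CC[C@H](C1)C(C)=C | intermediate
5 | trimethyl({1-[(4R)-4-(prop-1-en-2-yl)cyclopent-1-en-1-yl]cyclopropyl}oxy)silane | C[Si](C)(C)OC1(CC1)C2=CC[C@H](C2)C(C)=C | intermediate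
6 | 3-(prop-1-en-2-yl)-1-[1-(trimethylsilyloxy)cyclopropyl]-6-oxabicyclo[3.1.0]hexane, oxirane oxygen trans to isopropenyl | C=C(C)[C@@H]1C[C@H]2O[C@]2(C1)C3(CC3)O[Si](C)(C)C | intermediate
7 | 5-hydroxy-7-(prop-1-en-2-yl)spiro[3.4]octan-1-one, OH trans to isopropenyl, C1 cis to OH | C=C(C)[C@@H]1C[C@@H](O)[C@]2(C1)C(=O)CC2 | intermediate
8 | 1-oxo-7-(prop-1-en-2-yl)spiro[3.4]octan-5-yl 2-methylpropanoate | C=C(C)[C@@H]1C[C@@H](OC(=O)C(C)C)[C@]2(C1)C(=O)CC2 | intermediate
9 | 7-(prop-1-en-2-yl)-1-(trimethylsilyloxy)spiro[3.4]oct-1-en-5-yl 2-methylpropanoate | C=C(C)[C@@H]1C[C@@H](OC(=O)C(C)C)[C@]2(C1)C(O[Si](C)(C)C)=CC2 | intermediate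
10 | 1-oxo-7-(prop-1-en-2-yl)spiro[3.4]oct-2-en-5-yl 2-methylpropanoate | C=C(C)[C@@H]1C[C@@H](OC(=O)C(C)C)[C@]2(C1)C(=O)C=C2 | intermediate
11 | 1-hydroxy-1-methyl-7-(prop-1-en-2-yl)spiro[3.4]oct-2-en-5-yl 2-methylpropanoate | C=C(C)[C@@H]1C[C@@H](OC(=O)C(C)C)[C@]2(C1)[C@](C)(O)C=C2 | intermediate
12 | 3-methyl-1-oxo-7-(prop-1-en-2-yl)spiro[3.4]oct-2-en-5-yl 2-methylpropanoate, C1 trans to the ester | C=C(C)[C@@H]1C[C@@H](OC(=O)C(C)C)[C@@]2(C1)C(=O)C=C2C | intermediate
13 | 3-methyl-1-oxo-7-(prop-1-en-2-yl)spiro[3.4]octan-5-yl 2-methylpropanoate, 3-CH3 syn to C5 | C=C(C)[C@@H]1C[C@@H](OC(=O)C(C)C)[C@@]2(C1)C(=O)C[C@H]2C | intermediate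
14 | 1-propynyllithium | [Li]C#CC | starting material
15 | 1-hydroxy-3-methyl-7-(prop-1-en-2-yl)-1-(prop-1-yn-1-yl)spiro[3.4]octan-5-yl 2-methylpropanoate | C=C(C)[C@@H]1C[C@@H](OC(=O)C(C)C)[C@@]2(C1)[C@](O)(C#CC)C[C@H]2C | intermediate
16 | 6,10-dimethyl-8-oxo-2-(prop-1-en-2-yl)spiro[4.5]dec-6-en-4-yl 2-methylpropanoate | C=C(C)[C@@H]1C[C@@H](OC(=O)C(C)C)[C@@]2(C1)C(C)=CC(=O)C[C@H]2C | intermediate
17 | potassium 9-oxide of 16 (oxygen trans to the 10-methyl group) | C=C(C)[C@@H]1C[C@@H](OC(=O)C(C)C)[C@@]2(C1)C(C)=CC(=O)[C@H]([O-])[C@H]2C.[K+] | intermediate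
18 | (2S,4R,5R,9R,10S)-9-acetoxy-6,10-dimethyl-8-oxo-2-(prop-1-en-2-yl)spiro[4.5]dec-6-en-4-yl 2-methylpropanoate | C=C(C)[C@@H]1C[C@@H](OC(=O)C(C)C)[C@@]2(C1)C(C)=CC(=O)[C@H](OC(C)=O)[C@H]2C | target

Total step count: 12. Longest linear sequence: 12 steps (from 1).

Steps most likely to fail

Step 11. Four processes could spoil the step.
- The thiol may transfer hydrogen to the tertiary radical before ring closure.
- A 5-exo closure may compete.
- The thiyl radical may add to the isopropenyl group.
- Lithium salts may suppress the O–H activation.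

The fallback sets out from 3, comes back at 16, and makes the two ring bonds in separate, known operations.
- Horner–Wadsworth–Emmons olefination of 3 with triethyl phosphonoacetate and NaH should give the ethyl dienoate F1.
- Catalyst-controlled copper hydride 1,4-reduction follows (CuCl, NaOt-Bu, the matching enantiomer of p-tol-BINAP, polymethylhydrosiloxane). It should set C10 and give the γ,δ-unsaturated ester F2.
- 14 with BF3·OEt2 should convert the ester into the ynone F3.
- mCPBA should epoxidise the ring alkene anti to the isopropenyl group to give the epoxy ynone F4.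
- Cp2TiCl, made from Cp2TiCl2 and Mn, is a trivalent titanium reagent. It should open the epoxide to the tertiary C5 radical, which closes on the ynone anti to the titanium alkoxide to give the hydroxy enone F5.
- Acylation with isobutyryl chloride and pyridine then gives 16.

Step 9. The strained tertiary cyclobutenol may ionise or open electrocyclically under the acidic chromium reagent instead of undergoing the [3,3] shift. The fallback sets out from 11 and comes back at 12. A non-oxidative 1,3-transposition catalysed by Ph3SiOReO3 in Et2O at low temperature should give the secondary cyclobutenol F6. A separate Dess–Martin oxidation under buffered conditions then gives 12.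

Step 5. Facial selectivity may be poor, since only 1,3-induction from the isopropenyl group operates, and the peracid may also epoxidise that group. The fallback sets out from 3 and comes back at 6.
- Weitz–Scheffer epoxidation (H2O2, NaOH, MeOH) touches only the enone and should give the epoxy ketone F7.
- LiN(SiMe3)2 and Me3SiCl give its silyl enol ether F8.
- Et2Zn and CH2I2 cyclopropanate the enol ether to give 6.
- BF3·OEt2 then rearranges 6 to 7, and the diastereomers are separated at the crystalline ketol stage.

Further compounds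
F1 | step 11 | ethyl (2E)-3-[(4R)-4-(prop-1-en-2-yl)cyclopent-1-en-1-yl]but-2-enoate | CCOC(=O)/C=C(\C)C1=CC[C@H](C1)C(C)=C
F2 | step 11 | ethyl 3-[(4R)-4-(prop-1-en-2-yl)cyclopent-1-en-1-yl]butanoate, C3 configured as C10 of the target | CCOC(=O)C[C@@H](C)C1=CC[C@H](C1)C(C)=C
F3 | step 11 | 6-[(4R)-4-(prop-1-en-2-yl)cyclopent-1-en-1-yl]hept-2-yn-4-one, C6 configured as C10 of the target | CC#CC(=O)C[C@@H](C)C1=CC[C@H](C1)C(C)=C
F4 | step 11 | 6-[3-(prop-1-en-2-yl)-6-oxabicyclo[3.1.0]hexan-1-yl]hept-2-yn-4-one, oxirane oxygen trans to isopropenyl | C=C(C)[C@@H]1C[C@H]2O[C@]2(C1)[C@H](C)CC(=O)C#CC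
F5 | step 11 | 4-hydroxy-6,10-dimethyl-2-(prop-1-en-2-yl)spiro[4.5]dec-6-en-8-one | C=C(C)[C@@H]1C[C@@H](O)[C@@]2(C1)C(C)=CC(=O)C[C@H]2C
F6 | step 9 | 1-hydroxy-3-methyl-7-(prop-1-en-2-yl)spiro[3.4]oct-2-en-5-yl 2-methylpropanoate | C=C(C)[C@@H]1C[C@@H](OC(=O)C(C)C)[C@@]2(C1)[C@@H](O)C=C2C
F7 | step 5 | 1-[3-(prop-1-en-2-yl)-6-oxabicyclo[3.1.0]hexan-1-yl]ethanone, oxirane oxygen trans to isopropenyl | C=C(C)[C@@H]1C[C@H]2O[C@]2(C1)C(C)=O
F8 | step 5 | trimethyl({1-[3-(prop-1-en-2-yl)-6-oxabicyclo[3.1.0]hexan-1-yl]ethenyl}oxy)silane | C=C(C)[C@@H]1C[C@H]2O[C@]2(C1)C(=C)O[Si](C)(C)C
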